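Watch the fraction left.

the same everywhere: starting material 0.80 M
- birch: reagent 1.1 equiv; capture agent 0.24 M; run made earlier
- Monday's: reagent 1.00 equiv; capture agent 0.240 M; time 30 h
- Thursday's: reagent 1.20 equiv; capture agent 0.240 M; time 30 h
- Sunday's: reagent 3.00 equiv; capture agent 0.240 M; time 30 h

birch run (percent of the starting material charged)

| time / h | mono adduct / % | triple product / % | starting material / % |
|---|---|---|---|
| 8.00 | 84.8 | 1.6 | 13.1 |
| 15.0 | 89.8 | 1.7 | 6.5 |
| 25.0 | 92.2 | 2.2 | 3.7 |
| 30.0 | 92.3 | 2.7 | 2.9 |

(scatter of a reading: 0.3 percentage points)

- how much mono adduct is there at the end, in percent of the starting material charged: for each flask in turn (Monday's, Thursday's, Sunday's)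



Let L be the fraction of starting material left in the birch run. Reagent meets starting material and mono adduct at the same moments, so one exposure acts on both. For a small ratio s of the mono adduct's rate constant with reagent to the starting material's (the selectivity factor), the part lost beyond mono adduct is s times (ln(1/L) − (1 − L)). The birch reading at 30.0 h gives s = 0.0187.

Now climb down the ladder for Sunday's flask. Take the birch fall of starting material from 8.00 h to 15.0 h, count two reagent per mono adduct lost with 0.112 M reagent on average, and read 0.894 /M/h for the first addition, hence 0.0167 /M/h for the second. On the top rung, Sunday's starting material has a half-life of 0.323 h at the charged reagent. On the middle rung stands something unseen: the birch run at 30.0 h leaves 2.10 % of its charge unread. On the bottom rung, Sunday's mono adduct has a half-life of 25.9 h at the starting excess of reagent, far longer than that of the starting material. So Sunday's flask first fills with mono adduct and then slowly loses it. Count two reagent per mono adduct lost again: the excess of 2.00 then falls in step with the fraction f of mono adduct left, and f = 1/(1 + second constant × starting excess in c(reagent) × time). My reckoning for Sunday's flask is 55.5 %.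

The forecast gives 89.9 % for Monday's flask, 92.4 % for Thursday's and 60 % for Sunday's, the last higher than mine, with this ground: “If the bis-adduct step is reversible, the loss would be smaller”.

Monday's flask gives 89.4 %, Thursday's 92.1 % and Sunday's 56.5 %, so the forecast is right within the tolerance.

    starting material + reagent → mono adduct (k = 0.800 /M/h)
    reagent + mono adduct → bis adduct (k = 0.0160 /M/h)
    reagent + bis adduct → triple product (k = 1.00 /M/h)
    bis adduct + capture agent → trapped intermediate (k = 0.450 /M/h)

In Sunday's flask starting material stood at 0 % by 15.0 h, while reagent kept 49.4 % of its charge and mono adduct went on to bis adduct, which held 1.09 %, and triple product, at 24.4 %. By 30.0 h triple product stood at 39.5 % and mono adduct had fallen to 56.5 %, against 55.5 % reckoned. Thursday's flask ended with 1.07 % starting material, for which s gives 92.3 % mono adduct against the 92.1 % it held.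

(The readings are calculated on assumed constants; the scatter is artificial.)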